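The 1,2-dihydronaphthalene core is cut at C2–C3 and at C4–C4a. This leaves an α-bromo (3R)-3,3-diaryl-1-arylpropanone (ring A, the pendant aryl, C1, C2 and one aroyl group) and a two-carbon enaminone carrying C3, C4 and the second aroyl group. The key step joins them in one flask: the α-keto radical at C2 alkylates the enaminone at C3, then aqueous acid closes C4 onto C4a, the ring-A carbon para to the C7 hydroxyl. Ring A is unmasked as a free catechol while the pendant ring stays a diacetate, which decides which arene cyclises. C1 comes from a rhodium-catalysed asymmetric arylation of licochalcone B triacetate; C2 is set last by kinetic protonation.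

Key step: step 9

Remark: atom numbers C1–C8a are those of the dihydronaphthalene core and ring A is its benzo ring; licochalcone B and 2,2-dimethyl-1,3-benzodioxol-4-ol are taken as purchasable, and the 1,2-cis target is assumed to be the less stable C2 epimer, so C2 is set under kinetic control.

Step 1
Reactants: 1 licochalcone B [(E)-3-(3,4-dihydroxy-2-methoxyphenyl)-1-(4-hydroxyphenyl)prop-2-en-1-one]
Product: 2 licochalcone B triacetate [4-[(E)-3-(3,4-diacetoxy-2-methoxyphenyl)acryloyl]phenyl acetate]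
Conditions: Ac2O, pyridine, DMAP (cat.), CH2Cl2, 0 °C to rt
Reagents that add atoms: acetic anhydride, CC(=O)OC(C)=O
Why: Exhaustive O-acetylation of the three phenols (DMAP-catalysed acyl transfer) protects them and makes the 2-methoxy-3,4-dioxygenated ring electron-poor, which later keeps it out of the Friedel–Crafts closure.

Step 2
Reactants: 3 2,2-dimethyl-1,3-benzodioxol-4-ol
Product: 4 5-bromo-2,2-dimethyl-1,3-benzodioxol-4-ol
Conditions: NBS, i-Pr2NH (10 mol %), CH2Cl2, 0 °C
Reagents that add atoms: N-bromosuccinimide, O=C1CCC(=O)N1Br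
Why: Amine-mediated ortho-bromination of a phenol should deliver bromine to C5, the only free position ortho to the hydroxyl and also para to ring oxygen O1, as in the conversion of guaiacol into 6-bromoguaiacol.

Step 3
Reactants: 4 5-bromo-2,2-dimethyl-1,3-benzodioxol-4-ol
Product: 5 5-bromo-4-methoxy-2,2-dimethyl-1,3-benzodioxole
Conditions: MeI, K2CO3, acetone, 50 °C
Reagents that add atoms: iodomethane, CI
Why: Williamson O-methylation of the phenol installs the methoxy group that becomes C8–OMe of the target.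

Step 4
Reactants: 5 5-bromo-4-methoxy-2,2-dimethyl-1,3-benzodioxole
Product: 8 (4-methoxy-2,2-dimethyl-1,3-benzodioxol-5-yl)boronic acid, via aryllithium 6 (not isolated), via lithium aryltrimethoxyborate 7 (not isolated)
Conditions: n-BuLi, THF, –78 °C; B(OMe)3, –78 °C to rt; 0.5 M HCl, 0 °C (brief)
Reagents that add atoms: trimethyl borate, COB(OC)OC; water, O
Why: Bromine–lithium exchange gives an aryllithium stabilised by the ortho methoxy group, which is trapped by trimethyl borate and hydrolysed to the boronic acid in a short cold acidic work-up that the catechol acetonide should survive.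

Step 5
Reactants: 2 licochalcone B triacetate; 8 (4-methoxy-2,2-dimethyl-1,3-benzodioxol-5-yl)boronic acid
Product: 9 4-[(3R)-3-(3,4-diacetoxy-2-methoxyphenyl)-3-(4-methoxy-2,2-dimethyl-1,3-benzodioxol-5-yl)propanoyl]phenyl acetate
Conditions: [Rh(OH)(cod)]2 (1.5 mol %), (S)-BINAP (3.3 mol %), dioxane/H2O 10:1, 50 °C, excess 8
Reagents that add atoms: none
Why: Hayashi–Miyaura 1,4-addition, in which the aryl–rhodium species from transmetalation inserts the enone on the face dictated by (S)-BINAP (ligand enantiomer chosen from the usual facial model for acyclic E-enones) and so sets the diarylmethine stereocentre (future C1), while the base-free aqueous conditions should spare the aryl acetates.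

Step 6
Reactants: 9 4-[(3R)-3-(3,4-diacetoxy-2-methoxyphenyl)-3-(4-methoxy-2,2-dimethyl-1,3-benzodioxol-5-yl)propanoyl]phenyl acetate
Product: 11 4-[(2RS,3R)-2-bromo-3-(3,4-diacetoxy-2-methoxyphenyl)-3-(4-methoxy-2,2-dimethyl-1,3-benzodioxol-5-yl)propanoyl]phenyl acetate, via trimethylsilyl enol ether 10 (not isolated)
Conditions: TMSOTf, Et3N, CH2Cl2, 0 °C; then NBS, THF, –78 °C
Reagents that add atoms: N-bromosuccinimide, O=C1CCC(=O)N1Br
Why: Soft enolisation gives the Z silyl enol ether without touching the aryl acetates, and its bromination by NBS at –78 °C should outrun bromination of the electron-rich benzodioxole; C2 forms as an inconsequential epimer mixture and C3 is untouched.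

Step 7
Reactants: 12 4-hydroxyacetophenone
Product: 13 (E)-3-(dimethylamino)-1-(4-hydroxyphenyl)prop-2-en-1-one
Conditions: DMF dimethyl acetal (1.1 equiv), toluene, 110 °C
Reagents that add atoms: N,N-dimethylformamide dimethyl acetal, COC(OC)N(C)C
Why: Condensation of the methyl ketone with the formamide acetal (enaminone formation) gives the E push–pull alkene, and the small excess of reagent limits O-methylation of the phenol.

Step 8
Reactants: 13 (E)-3-(dimethylamino)-1-(4-hydroxyphenyl)prop-2-en-1-one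
Product: 14 4-[(E)-3-(dimethylamino)acryloyl]phenyl acetate
Conditions: Ac2O, Et3N, DMAP (cat.), CH2Cl2, 0 °C
Reagents that add atoms: acetic anhydride, CC(=O)OC(C)=O
Why: O-acetylation of the phenol (the vinylogous amide carbon is not acylated by Ac2O at 0 °C) removes the acidic OH before the radical step.

Step 9
Reactants: 11 4-[(2RS,3R)-2-bromo-3-(3,4-diacetoxy-2-methoxyphenyl)-3-(4-methoxy-2,2-dimethyl-1,3-benzodioxol-5-yl)propanoyl]phenyl acetate; 14 4-[(E)-3-(dimethylamino)acryloyl]phenyl acetate
Product: 17 (1S,2RS)-2,3-bis(4-acetoxybenzoyl)-1-(3,4-diacetoxy-2-methoxyphenyl)-6,7-dihydroxy-8-methoxy-1,2-dihydronaphthalene, via alkylated enaminone 15 (not isolated), via catechol formyl diketone 16 (not isolated)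
Conditions: fac-Ir(ppy)3 (1 mol %), NaHCO3, 14 (1.5 equiv), degassed MeCN, blue LEDs, rt; then TFA/H2O 9:1, 40 °C, argon
Reagents that add atoms: none
Why: Photoexcited fac-Ir(ppy)3 reduces the C–Br bond of 11 and the electrophilic α-keto radical at C2 adds to the nucleophilic α-carbon of push–pull alkene 14 (C2–C3 bond); oxidation of the α-amino radical by the oxidised photocatalyst and loss of a proton give vinylogous amide 15. Aqueous TFA then hydrolyses the enaminone to the formyl diketone and cleaves the acetonide (16), the ring-A carbon para to the free C7 hydroxyl attacks the protonated aldehyde (C4–C4a bond), and the benzylic carbinol dehydrates into conjugation with the C3 aroyl group. The closest known reaction types are the photoredox α-alkylation of enaminones by α-bromo carbonyl compounds and the Bradsher-type cyclodehydration of γ-aryl α-formyl ketones to dihydronaphthalenes. The six-membered carbocycle closes by a 6-exo-trig Friedel–Crafts hydroxyalkylation (arene carbon onto the exocyclic C=O). No stereocentre is set with control: C1 is carried through untouched, and C2 forms and equilibrates as an epimer mixture that step 11 corrects. The step needs arene selectivity (ring A, not the pendant ring), secured by the free para-hydroxy catechol against the deactivated diacetate, and C- over O-cyclisation (furan formation), favoured by the nucleophilicity of the unmasked catechol ring.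

Step 10
Reactants: 17 (1S,2RS)-2,3-bis(4-acetoxybenzoyl)-1-(3,4-diacetoxy-2-methoxyphenyl)-6,7-dihydroxy-8-methoxy-1,2-dihydronaphthalene
Product: 18 (1S,2RS)-2,3-bis(4-hydroxybenzoyl)-1-(3,4-dihydroxy-2-methoxyphenyl)-6,7-dihydroxy-8-methoxy-1,2-dihydronaphthalene (target together with its C2 epimer)
Conditions: HCl (1.25 M in MeOH), degassed, 40 °C
Reagents that add atoms: none
Why: Acid-catalysed transesterification of the four aryl acetates with methanol frees all phenols under non-oxidising conditions; C2 equilibrates here, which step 11 corrects.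

Step 11
Reactants: 18 (1S,2RS)-2,3-bis(4-hydroxybenzoyl)-1-(3,4-dihydroxy-2-methoxyphenyl)-6,7-dihydroxy-8-methoxy-1,2-dihydronaphthalene
Product: 20 (1S,2S)-2,3-bis(4-hydroxybenzoyl)-1-(3,4-dihydroxy-2-methoxyphenyl)-6,7-dihydroxy-8-methoxy-1,2-dihydronaphthalene, via heptakis(trimethylsilyl) dienol ether 19 (not isolated)
Conditions: TMSOTf (9 equiv), Et3N (12 equiv), CH2Cl2, 0 °C to rt; then citric acid (excess over Et3N), MeOH, –78 to –20 °C
Reagents that add atoms: none
Why: Soft enolisation silylates the six phenols and turns the C2 ketone into its silyl dienol ether (C2 trigonal), and low-temperature protodesilylation should then deliver the proton to the α-carbon C2 from the face opposite the C1 aryl group (held pseudoaxial by the peri C8 methoxy group), giving the 1,2-cis (1S,2S) isomer by kinetic protonation under substrate control while the aryl silyl ethers are methanolysed.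

Compound list
1 | licochalcone B, (E)-3-(3,4-dihydroxy-2-methoxyphenyl)-1-(4-hydroxyphenyl)prop-2-en-1-one | COc1c(/C=C/C(=O)c2ccc(O)cc2)ccc(O)c1O | starting material
2 | licochalcone B triacetate | COc1c(/C=C/C(=O)c2ccc(OC(C)=O)cc2)ccc(OC(C)=O)c1OC(C)=O | intermediate
3 | 2,2-dimethyl-1,3-benzodioxol-4-ol | CC1(C)Oc2cccc(O)c2O1 | starting material
4 | 5-bromo-2,2-dimethyl-1,3-benzodioxol-4-ol | CC1(C)Oc2ccc(Br)c(O)c2O1 | intermediate
5 | 5-bromo-4-methoxy-2,2-dimethyl-1,3-benzodioxole | CC1(C)Oc2ccc(Br)c(OC)c2O1 | intermediate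
6 | (4-methoxy-2,2-dimethyl-1,3-benzodioxol-5-yl)lithium, not isolated | CC1(C)Oc2ccc([Li])c(OC)c2O1 | intermediate
7 | lithium trimethoxy(4-methoxy-2,2-dimethyl-1,3-benzodioxol-5-yl)borate, not isolated | [Li+].CO[B-](OC)(OC)c1ccc2OC(C)(C)Oc2c1OC | intermediate
8 | (4-methoxy-2,2-dimethyl-1,3-benzodioxol-5-yl)boronic acid | COc1c(B(O)O)ccc2OC(C)(C)Oc12 | intermediate
9 | 4-[(3R)-3-(3,4-diacetoxy-2-methoxyphenyl)-3-(4-methoxy-2,2-dimethyl-1,3-benzodioxol-5-yl)propanoyl]phenyl acetate | CC(=O)Oc1ccc(cc1)C(=O)C[C@@H](c1ccc(OC(C)=O)c(OC(C)=O)c1OC)c1ccc2OC(C)(C)Oc2c1OC | intermediate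
10 | (Z)-trimethylsilyl enol ether of 9, not isolated | CC(=O)Oc1ccc(cc1)/C(O[Si](C)(C)C)=C/[C@@H](c1ccc(OC(C)=O)c(OC(C)=O)c1OC)c1ccc2OC(C)(C)Oc2c1OC | intermediate
11 | 4-[(2RS,3R)-2-bromo-3-(3,4-diacetoxy-2-methoxyphenyl)-3-(4-methoxy-2,2-dimethyl-1,3-benzodioxol-5-yl)propanoyl]phenyl acetate (C2 epimers) | CC(=O)Oc1ccc(cc1)C(=O)C(Br)[C@@H](c1ccc(OC(C)=O)c(OC(C)=O)c1OC)c1ccc2OC(C)(C)Oc2c1OC | intermediate
12 | 4-hydroxyacetophenone | CC(=O)c1ccc(O)cc1 | starting material
13 | (E)-3-(dimethylamino)-1-(4-hydroxyphenyl)prop-2-en-1-one | CN(C)/C=C/C(=O)c1ccc(O)cc1 | intermediate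
14 | 4-[(E)-3-(dimethylamino)acryloyl]phenyl acetate | CN(C)/C=C/C(=O)c1ccc(OC(C)=O)cc1 | intermediate
15 | 1,4-bis(4-acetoxyphenyl)-2-[(dimethylamino)methylidene]-3-[(R)-(3,4-diacetoxy-2-methoxyphenyl)(4-methoxy-2,2-dimethyl-1,3-benzodioxol-5-yl)methyl]butane-1,4-dione, C3 epimers, alkene drawn E, not isolated | CN(C)/C=C(/C(=O)c1ccc(OC(C)=O)cc1)C(C(=O)c1ccc(OC(C)=O)cc1)[C@@H](c1ccc(OC(C)=O)c(OC(C)=O)c1OC)c1ccc2OC(C)(C)Oc2c1OC | intermediate
16 | 1,4-bis(4-acetoxyphenyl)-2-formyl-3-[(R)-(3,4-diacetoxy-2-methoxyphenyl)(3,4-dihydroxy-2-methoxyphenyl)methyl]butane-1,4-dione, C2 and C3 epimers, not isolated | O=CC(C(=O)c1ccc(OC(C)=O)cc1)C(C(=O)c1ccc(OC(C)=O)cc1)[C@@H](c1ccc(OC(C)=O)c(OC(C)=O)c1OC)c1ccc(O)c(O)c1OC | intermediate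
17 | (1S,2RS)-2,3-bis(4-acetoxybenzoyl)-1-(3,4-diacetoxy-2-methoxyphenyl)-6,7-dihydroxy-8-methoxy-1,2-dihydronaphthalene (C2 epimers) | COc1c([C@H]2c3c(cc(O)c(O)c3OC)C=C(C(=O)c3ccc(OC(C)=O)cc3)C2C(=O)c2ccc(OC(C)=O)cc2)ccc(OC(C)=O)c1OC(C)=O | intermediate
18 | (1S,2RS)-2,3-bis(4-hydroxybenzoyl)-1-(3,4-dihydroxy-2-methoxyphenyl)-6,7-dihydroxy-8-methoxy-1,2-dihydronaphthalene (C2 epimers) | COc1c([C@H]2c3c(cc(O)c(O)c3OC)C=C(C(=O)c3ccc(O)cc3)C2C(=O)c2ccc(O)cc2)ccc(O)c1O | intermediate
19 | hexa-O-trimethylsilyl ether and C2 trimethylsilyl dienol ether of 18, C1 configuration as in 18, not isolated | COc1c([C@H]2c3c(cc(O[Si](C)(C)C)c(O[Si](C)(C)C)c3OC)C=C(C(=O)c3ccc(O[Si](C)(C)C)cc3)C2=C(O[Si](C)(C)C)c2ccc(O[Si](C)(C)C)cc2)ccc(O[Si](C)(C)C)c1O[Si](C)(C)C | intermediate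
20 | (1S,2S)-2,3-bis(4-hydroxybenzoyl)-1-(3,4-dihydroxy-2-methoxyphenyl)-6,7-dihydroxy-8-methoxy-1,2-dihydronaphthalene | COc1c([C@H]2c3c(cc(O)c(O)c3OC)C=C(C(=O)c3ccc(O)cc3)[C@H]2C(=O)c2ccc(O)cc2)ccc(O)c1O | target

Total step count: 11. Longest linear sequence: 8 steps (steps 2, 3, 4, 5, 6, 9, 10 and 11).

Steps most likely to fail

Step 9. Radical capture by the enaminone may be too slow, so that loss of HBr from 11 or a 1,2-aryl shift of the radical competes. In the acid stage, O-cyclisation to a furan or intermolecular hydroxyalkylation of the catechol ring by aldehyde from excess 14 may erode the closure. The fallback reverses the polarity of the C2–C3 union. 12 is acetylated (Ac2O, pyridine) to 4-acetylphenyl acetate F1. F1 is converted with HC(OMe)3/BF3·OEt2 and then i-Pr2NEt into 4-(3,3-dimethoxypropanoyl)phenyl acetate F2, which is brominated (NBS, NH4OAc cat.) to 4-(2-bromo-3,3-dimethoxypropanoyl)phenyl acetate F3. The silyl enol ether 10, made from 9 as in step 6 and isolated by non-aqueous work-up, is then alkylated by the α-keto radical of F3 (fac-Ir(ppy)3, blue LEDs, MeCN; the known photoredox α-alkylation of enol silanes to 1,4-diketones) to give the acetal diketone F4. TFA/H2O then closes and dehydrates F4 to 17 as in the second stage of step 9. This fallback sets out from 12 and 9 and comes back at 17.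

Step 11. Facial selectivity of the protonation may be poor, protonation may occur at the γ-carbon C4, or the cis product may re-equilibrate during desilylation. In the fallback, 18 is silylated (TBSCl, imidazole, DMF) to the hexakis(tert-butyldimethylsilyl) ether F6 and deprotonated with KN(SiMe3)2 (THF, –78 °C). The potassium dienolate is quenched at –78 °C with 2,6-di-tert-butylphenol, a bulky proton donor (the classical kinetic α-protonation of a metal dienolate), to give the 1,2-cis hexakis(tert-butyldimethylsilyl) ether F7. HF·pyridine (THF/pyridine, 0 °C) then desilylates F7 under weakly acidic conditions. This fallback sets out from 18 and comes back at 20.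

Step 5. Protodeboronation of the electron-rich ortho-methoxy boronic acid may outpace transmetalation and insertion, and enantiofacial control may be weak for this doubly ortho-methoxylated diarylmethine. In the fallback, 2 and 8 are coupled without asymmetric induction by Pd(OAc)2/2,2'-bipyridine in AcOH/THF/H2O (conjugate addition by an aryl complex of divalent palladium) to give the racemic ketone rac-9 F5, which is resolved by preparative chiral SFC. This fallback sets out from 2 and 8 and comes back at 9.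

Further compounds
F1 | step 9 | 4-acetylphenyl acetate | CC(=O)Oc1ccc(cc1)C(C)=O
F2 | step 9 | 4-(3,3-dimethoxypropanoyl)phenyl acetate | COC(OC)CC(=O)c1ccc(OC(C)=O)cc1
F3 | step 9 | 4-(2-bromo-3,3-dimethoxypropanoyl)phenyl acetate | COC(OC)C(Br)C(=O)c1ccc(OC(C)=O)cc1
F4 | step 9 | 1,4-bis(4-acetoxyphenyl)-2-(dimethoxymethyl)-3-[(R)-(3,4-diacetoxy-2-methoxyphenyl)(4-methoxy-2,2-dimethyl-1,3-benzodioxol-5-yl)methyl]butane-1,4-dione (C2 and C3 epimers) | COC(OC)C(C(=O)c1ccc(OC(C)=O)cc1)C(C(=O)c1ccc(OC(C)=O)cc1)[C@@H](c1ccc(OC(C)=O)c(OC(C)=O)c1OC)c1ccc2OC(C)(C)Oc2c1OC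
F5 | step 5 | rac-9, racemic 4-[3-(3,4-diacetoxy-2-methoxyphenyl)-3-(4-methoxy-2,2-dimethyl-1,3-benzodioxol-5-yl)propanoyl]phenyl acetate | CC(=O)Oc1ccc(cc1)C(=O)CC(c1ccc(OC(C)=O)c(OC(C)=O)c1OC)c1ccc2OC(C)(C)Oc2c1OC
F6 | step 11 | hexakis(tert-butyldimethylsilyl) ether of 18 (1S,2RS) | COc1c([C@H]2c3c(cc(O[Si](C)(C)C(C)(C)C)c(O[Si](C)(C)C(C)(C)C)c3OC)C=C(C(=O)c3ccc(O[Si](C)(C)C(C)(C)C)cc3)C2C(=O)c2ccc(O[Si](C)(C)C(C)(C)C)cc2)ccc(O[Si](C)(C)C(C)(C)C)c1O[Si](C)(C)C(C)(C)C
F7 | step 11 | hexakis(tert-butyldimethylsilyl) ether of 20 (1S,2S) | COc1c([C@H]2c3c(cc(O[Si](C)(C)C(C)(C)C)c(O[Si](C)(C)C(C)(C)C)c3OC)C=C(C(=O)c3ccc(O[Si](C)(C)C(C)(C)C)cc3)[C@H]2C(=O)c2ccc(O[Si](C)(C)C(C)(C)C)cc2)ccc(O[Si](C)(C)C(C)(C)C)c1O[Si](C)(C)C(C)(C)C
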